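**Strategy.** Locants: decalin C1–C10, with C4 (CH carrying the acid chain), C5 (angular C–Me), C8 (CHMe), C9 (C–Me/benzyl), C10 (angular CH); ring A = C1–C5/C10, ring B = C5–C10. Ring B is disconnected at C7–C8, treated as the CH–C(=O) bond of a β-keto ester lying between C6H2 and quaternary C9. The key step, a Michael–Dieckmann annulation of monocyclic keto ester 10 with tert-butyl acrylate, forms C5–C6 and then C7–C8 in one operation, fixes quaternary C5 trans to the C10 side chain and closes ring B. The resulting C8 ketone/C7 ester pair then directs benzylation at C9 and is later converted into the C8 methine.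

Key step: step 7

Remark (naming): α is the face of the C5 methyl and β the face of H-10; Ar = 2-(benzyloxy)-5-methoxy-3-methylphenyl; "decalin" names use the skeleton locants above, and the SMILES in the compound list fix the absolute configuration.

Step 1
Reactants: 1 4-methoxy-2-methylphenol
Product: 2 2-(hydroxymethyl)-4-methoxy-6-methylphenol
Conditions: 37% aq. CH2O, NaOH (cat.), H2O, rt
Reagents that add atoms: formaldehyde, C=O
Why: Base-mediated ortho-hydroxymethylation of the phenol (Lederer–Manasse reaction) can only take the single free ortho position, because the para position carries the methoxy group and the other ortho position the methyl group.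

Step 2
Reactants: 2 2-(hydroxymethyl)-4-methoxy-6-methylphenol
Product: 3 [2-(benzyloxy)-5-methoxy-3-methylphenyl]methanol
Conditions: BnBr, K2CO3, acetone, reflux
Reagents that add atoms: benzyl bromide, BrCc1ccccc1
Why: Williamson etherification, in which the phenoxide formed with K2CO3 is alkylated far faster than the neutral benzylic alcohol.

Step 3
Reactants: 3 [2-(benzyloxy)-5-methoxy-3-methylphenyl]methanol
Product: 4 2-(benzyloxy)-1-(bromomethyl)-5-methoxy-3-methylbenzene
Conditions: PBr3, Et2O, 0 °C
Reagents that add atoms: phosphorus tribromide, BrP(Br)Br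
Why: PBr3 converts the primary benzylic alcohol into the bromide by SN2 displacement of the intermediate phosphite ester.

Step 4
Reactants: 5 2-methylcyclohex-2-en-1-one
Product: 6 (R)-2-methylcyclohex-2-en-1-ol
Conditions: (S)-2-methyl-CBS-oxazaborolidine (10 mol%), BH3·SMe2, THF, −20 °C
Reagents that add atoms: none
Why: CBS reduction, in which the oxazaborolidine–borane complex delivers hydride to one carbonyl face with the trisubstituted alkenyl carbon as the large group, which should give the (R)-allylic alcohol.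

Step 5
Reactants: 6 (R)-2-methylcyclohex-2-en-1-ol
Product: 8 methyl 2-[(1R)-2-methylcyclohex-2-en-1-yl]propanoate (both epimers at the propanoate α-carbon), via mixed ketene acetal 7 (not isolated)
Conditions: EtC(OMe)3, EtCO2H (cat.), xylene, 140 °C, MeOH distilled off
Reagents that add atoms: trimethyl orthopropionate, CCC(OC)(OC)OC
Why: Johnson–Claisen rearrangement, in which ketene acetal 7 rearranges suprafacially so that the C–O stereocentre of 6 is transferred to the new C–C stereocentre C10 on the same ring face, while the propanoate α-carbon needs no control because it is enolised later.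

Step 6
Reactants: 8 methyl 2-[(1R)-2-methylcyclohex-2-en-1-yl]propanoate
Product: 10 methyl 2-[(1S)-2-methyl-3-oxocyclohexyl]propanoate (epimers at ring C2 and at the α-carbon), via alkylborane 9 (not isolated)
Conditions: BH3·SMe2, THF, 0 °C to rt; then [C5H5NH][CrO3Cl], CH2Cl2, reflux
Reagents that add atoms: pyridinium chlorochromate, [O-][Cr](=O)(=O)Cl.c1cc[nH+]cc1
Why: Hydroboration places boron on the less substituted alkene carbon (C4) and direct chlorochromate oxidation of the alkylborane gives the ketone, the epimerisable centres being irrelevant at this stage.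

Step 7
Reactants: 10 methyl 2-[(1S)-2-methyl-3-oxocyclohexyl]propanoate
Product: 12 tert-butyl 5α,9-dimethyl-4,8-dioxo-trans-decalin-7-carboxylate (10β-H; C7/C9 epimers; partly enolised), via Michael adduct 11 (not isolated)
Conditions: tert-butyl acrylate, KOt-Bu (0.2 equiv), t-BuOH–THF, 0 °C; then KOt-Bu (2.2 equiv), THF, rt; AcOH
Reagents that add atoms: tert-butyl acrylate, C=CC(=O)OC(C)(C)C
Why: Catalytic KOt-Bu equilibrates 10 to its more substituted C4–C5 enolate, which adds to the acrylate to give 11 with the new C5–C6 bond; with excess base the tert-butyl ester enolate at C7 attacks the methyl ester carbon C8 and expels methoxide, so that ring B is closed by the C7–C8 bond. The closest known reaction type is the tandem Michael–Dieckmann (Michael–Claisen) annulation of enolates with acrylates. Ring B closes by a 6-exo-trig acyl substitution of an ester enolate. C5 is the only new fixed stereocentre: the acceptor approaches the enolate face opposite the C10 side chain, as in annulations of 2,3-dialkylcyclohexanones, which places the C5 methyl cis to that chain and gives the trans ring fusion, while C7 and C9 stay epimerisable. The step needs alkylation at C5 and not C3, and closure C7 to C8 and not the competing Claisen modes (C3 or C9 enolate onto an ester), which lead to non-enolisable bridged or quaternary β-dicarbonyls. The reversible alkoxide conditions should funnel these into 12, the only product withdrawn from the equilibria as a stabilised β-keto ester enolate.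

Step 8
Reactants: 12 tert-butyl 5α,9-dimethyl-4,8-dioxo-trans-decalin-7-carboxylate
Product: 13 tert-butyl 5α,9-dimethyl-8-oxo-4-(trifluoromethylsulfonyloxy)-trans-decal-3-ene-7-carboxylate
Conditions: KN(SiMe3)2 (2.1 equiv), THF, −78 °C; PhNTf2 (1.05 equiv), −78 to 0 °C
Reagents that add atoms: N-phenylbis(trifluoromethanesulfonimide), O=S(=O)(N(c1ccccc1)S(=O)(=O)C(F)(F)F)C(F)(F)F
Why: Of the two enolates formed, the simple ketone enolate (C3–C4, the only enolisable side of the C4 ketone) is far more nucleophilic at oxygen than the stabilised β-keto ester enolate and is triflated selectively, which masks C4 as a non-acidic enol triflate for later cross-coupling.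

Step 9
Reactants: 13 tert-butyl 5α,9-dimethyl-8-oxo-4-(trifluoromethylsulfonyloxy)-trans-decal-3-ene-7-carboxylate; 4 2-(benzyloxy)-1-(bromomethyl)-5-methoxy-3-methylbenzene
Product: 14 tert-butyl 9β-(ArCH2)-5α,9α-dimethyl-8-oxo-4-(trifluoromethylsulfonyloxy)-trans-decal-3-ene-7-carboxylate
Conditions: LiN(i-Pr)2 (2.3 equiv), THF, −78 to 0 °C; then 4, −78 °C to rt
Reagents that add atoms: none
Why: γ-Alkylation of a β-keto ester dianion, in which the second deprotonation can only occur at C9 and the benzyl bromide approaches from the β face, opposite the axial C5 methyl that shields the α face, so that C9 becomes quaternary with methyl α and benzyl β.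

Step 10
Reactants: 14 tert-butyl 9β-(ArCH2)-5α,9α-dimethyl-8-oxo-4-(trifluoromethylsulfonyloxy)-trans-decal-3-ene-7-carboxylate
Product: 16 9β-(ArCH2)-5α,9α-dimethyl-8-oxo-trans-decal-3-en-4-yl trifluoromethanesulfonate, via β-keto acid 15 (not isolated)
Conditions: CF3CO2H, CH2Cl2, rt; then toluene, 80 °C
Reagents that add atoms: none
Why: Acidolysis of the tert-butyl ester gives β-keto acid 15, which decarboxylates on warming, while the benzyl aryl ether and the enol triflate should survive.

Step 11
Reactants: 16 9β-(ArCH2)-5α,9α-dimethyl-8-oxo-trans-decal-3-en-4-yl trifluoromethanesulfonate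
Product: 17 9β-(ArCH2)-5α,9α-dimethyl-8-methylene-trans-decal-3-en-4-yl trifluoromethanesulfonate
Conditions: Zn, CH2Br2, TiCl4, THF–CH2Cl2, 0 °C to rt
Reagents that add atoms: dibromomethane, BrCBr
Why: Takai–Lombardo methylenation is non-basic and suited to hindered, enolisable ketones flanked by a quaternary carbon.

Step 12
Reactants: 17 9β-(ArCH2)-5α,9α-dimethyl-8-methylene-trans-decal-3-en-4-yl trifluoromethanesulfonate
Product: 18 9β-(ArCH2)-5α,8α,9α-trimethyl-trans-decal-3-en-4-yl trifluoromethanesulfonate
Conditions: H2 (4 atm), RhCl(PPh3)3 (cat.), benzene–EtOH, rt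
Reagents that add atoms: none
Why: Homogeneous hydrogenation should reduce only the 1,1-disubstituted exocyclic alkene and add hydrogen from the β face, away from the axial C9 methyl, giving the equatorial α C8 methyl without touching the enol triflate or the benzyl ether.

Step 13
Reactants: 18 9β-(ArCH2)-5α,8α,9α-trimethyl-trans-decal-3-en-4-yl trifluoromethanesulfonate
Product: 19 benzyl 3-[9β-(ArCH2)-5α,8α,9α-trimethyl-trans-decal-3-en-4-yl]propanoate
Conditions: BrZnCH2CH2CO2Bn (from benzyl 3-bromopropanoate, Zn, LiCl, THF), Pd(PPh3)4 (cat.), THF–DMA, 50 °C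
Reagents that add atoms: [3-(benzyloxy)-3-oxopropyl]zinc bromide, Br[Zn]CCC(=O)OCc1ccccc1 (made in the flask from benzyl 3-bromopropanoate, BrCCC(=O)OCc1ccccc1)
Why: Negishi coupling of the alkenyl triflate with the ester-bearing alkylzinc bromide puts the three-carbon chain on sp2 C4, so that the C4 hydrogen can be delivered last.

Step 14
Reactants: 19 benzyl 3-[9β-(ArCH2)-5α,8α,9α-trimethyl-trans-decal-3-en-4-yl]propanoate
Product: 21 benzyl 3-[9β-(ArCH2)-5α,8α,9α-trimethyl-3-oxo-trans-decalin-4α-yl]propanoate, via alkylborane 20 (not isolated)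
Conditions: BH3·SMe2, THF, 0 °C to rt; then [C5H5NH][CrO3Cl], CH2Cl2, reflux
Reagents that add atoms: pyridinium chlorochromate, [O-][Cr](=O)(=O)Cl.c1cc[nH+]cc1
Why: Hydroboration adds B–H syn across C3=C4 from the β face, anti to the axial C5 methyl, with boron on the less substituted C3, which fixes H-4 β and the chain α, and chlorochromate oxidation of the alkylborane gives the C3 ketone.

Step 15
Reactants: 21 benzyl 3-[9β-(ArCH2)-5α,8α,9α-trimethyl-3-oxo-trans-decalin-4α-yl]propanoate
Product: 22 benzyl 3-[9β-(ArCH2)-5α,8α,9α-trimethyl-3-(propan-2-ylidene)-trans-decalin-4α-yl]propanoate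
Conditions: TiCl3(DME)1.5, Zn(Cu), acetone (excess), DME, reflux
Reagents that add atoms: acetone, CC(C)=O
Why: Mixed McMurry coupling with an excess of acetone converts the C3 ketone into the tetrasubstituted isopropylidene under non-basic conditions, which should limit epimerisation at C4.

Step 16
Reactants: 22 benzyl 3-[9β-(ArCH2)-5α,8α,9α-trimethyl-3-(propan-2-ylidene)-trans-decalin-4α-yl]propanoate
Product: 23 3-[9β-(2-hydroxy-5-methoxy-3-methylbenzyl)-5α,8α,9α-trimethyl-3-(propan-2-ylidene)-trans-decalin-4α-yl]propanoic acid (target; 4S,5R,8R,9S,10R in skeleton locants)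
Conditions: H2 (1 atm), 10% Pd/C, EtOAc, rt
Reagents that add atoms: none
Why: Hydrogenolysis cleaves the benzyl aryl ether and the benzyl ester in one operation, while the tetrasubstituted alkene should be too hindered to be reduced.

**Compound list**

1 | 4-methoxy-2-methylphenol | COc1ccc(O)c(C)c1 | starting material
2 | 2-(hydroxymethyl)-4-methoxy-6-methylphenol | COc1cc(C)c(O)c(CO)c1 | intermediate
3 | [2-(benzyloxy)-5-methoxy-3-methylphenyl]methanol | COc1cc(C)c(OCc2ccccc2)c(CO)c1 | intermediate
4 | 2-(benzyloxy)-1-(bromomethyl)-5-methoxy-3-methylbenzene | COc1cc(C)c(OCc2ccccc2)c(CBr)c1 | intermediate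
5 | 2-methylcyclohex-2-en-1-one | CC1=CCCCC1=O | starting material
6 | (R)-2-methylcyclohex-2-en-1-ol | O[C@@H]1CCCC=C1C | intermediate
7 | mixed ketene acetal, 1-methoxy-1-[(1R)-2-methylcyclohex-2-en-1-yloxy]prop-1-ene (not isolated) | CC=C(OC)O[C@@H]1CCCC=C1C | intermediate
8 | methyl 2-[(1R)-2-methylcyclohex-2-en-1-yl]propanoate | COC(=O)C(C)[C@H]1CCCC=C1C | intermediate
9 | alkylborane, methyl 2-[(1S)-3-boranyl-2-methylcyclohexyl]propanoate (not isolated) | COC(=O)C(C)[C@H]1CCCC(B)C1C | intermediate
10 | methyl 2-[(1S)-2-methyl-3-oxocyclohexyl]propanoate | COC(=O)C(C)[C@H]1CCCC(=O)C1C | intermediate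
11 | Michael adduct, methyl 2-[(1R,2R)-2-(3-tert-butoxy-3-oxopropyl)-2-methyl-3-oxocyclohexyl]propanoate (not isolated) | COC(=O)C(C)[C@H]1CCCC(=O)[C@]1(C)CCC(=O)OC(C)(C)C | intermediate
12 | tert-butyl 5α,9-dimethyl-4,8-dioxo-trans-decalin-7-carboxylate | CC1[C@H]2CCCC(=O)[C@]2(C)CC(C(=O)OC(C)(C)C)C1=O | intermediate
13 | tert-butyl 5α,9-dimethyl-8-oxo-4-(trifluoromethylsulfonyloxy)-trans-decal-3-ene-7-carboxylate | CC1[C@H]2CCC=C(OS(=O)(=O)C(F)(F)F)[C@]2(C)CC(C(=O)OC(C)(C)C)C1=O | intermediate
14 | tert-butyl 9β-(ArCH2)-5α,9α-dimethyl-8-oxo-4-(trifluoromethylsulfonyloxy)-trans-decal-3-ene-7-carboxylate | COc1cc(C)c(OCc2ccccc2)c(C[C@]3(C)[C@H]4CCC=C(OS(=O)(=O)C(F)(F)F)[C@]4(C)CC(C(=O)OC(C)(C)C)C3=O)c1 | intermediate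
15 | β-keto acid corresponding to 14 (not isolated) | COc1cc(C)c(OCc2ccccc2)c(C[C@]3(C)[C@H]4CCC=C(OS(=O)(=O)C(F)(F)F)[C@]4(C)CC(C(=O)O)C3=O)c1 | intermediate
16 | 9β-(ArCH2)-5α,9α-dimethyl-8-oxo-trans-decal-3-en-4-yl trifluoromethanesulfonate | COc1cc(C)c(OCc2ccccc2)c(C[C@]3(C)[C@H]4CCC=C(OS(=O)(=O)C(F)(F)F)[C@]4(C)CCC3=O)c1 | intermediate
17 | 9β-(ArCH2)-5α,9α-dimethyl-8-methylene-trans-decal-3-en-4-yl trifluoromethanesulfonate | COc1cc(C)c(OCc2ccccc2)c(C[C@]3(C)[C@H]4CCC=C(OS(=O)(=O)C(F)(F)F)[C@]4(C)CCC3=C)c1 | intermediate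
18 | 9β-(ArCH2)-5α,8α,9α-trimethyl-trans-decal-3-en-4-yl trifluoromethanesulfonate | COc1cc(C)c(OCc2ccccc2)c(C[C@]3(C)[C@H]4CCC=C(OS(=O)(=O)C(F)(F)F)[C@]4(C)CC[C@H]3C)c1 | intermediate
19 | benzyl 3-[9β-(ArCH2)-5α,8α,9α-trimethyl-trans-decal-3-en-4-yl]propanoate | COc1cc(C)c(OCc2ccccc2)c(C[C@]3(C)[C@H]4CCC=C(CCC(=O)OCc5ccccc5)[C@]4(C)CC[C@H]3C)c1 | intermediate
20 | alkylborane, 3β-boranyl-4β-H adduct of 19 (not isolated) | COc1cc(C)c(OCc2ccccc2)c(C[C@]3(C)[C@H]4CC[C@H](B)[C@@H](CCC(=O)OCc5ccccc5)[C@]4(C)CC[C@H]3C)c1 | intermediate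
21 | benzyl 3-[9β-(ArCH2)-5α,8α,9α-trimethyl-3-oxo-trans-decalin-4α-yl]propanoate | COc1cc(C)c(OCc2ccccc2)c(C[C@]3(C)[C@H]4CCC(=O)[C@@H](CCC(=O)OCc5ccccc5)[C@]4(C)CC[C@H]3C)c1 | intermediate
22 | benzyl 3-[9β-(ArCH2)-5α,8α,9α-trimethyl-3-(propan-2-ylidene)-trans-decalin-4α-yl]propanoate | COc1cc(C)c(OCc2ccccc2)c(C[C@]3(C)[C@H]4CCC(=C(C)C)[C@@H](CCC(=O)OCc5ccccc5)[C@]4(C)CC[C@H]3C)c1 | intermediate
23 | 3-[9β-(2-hydroxy-5-methoxy-3-methylbenzyl)-5α,8α,9α-trimethyl-3-(propan-2-ylidene)-trans-decalin-4α-yl]propanoic acid, CNP0299684.2 | COc1cc(C)c(O)c(C[C@]2(C)[C@H]3CCC(=C(C)C)[C@@H](CCC(=O)O)[C@]3(C)CC[C@H]2C)c1 | target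

**Totals.** Total step count: 16. Longest linear sequence: 13 steps (5 to 23, steps 4 to 16); the aryl branch (steps 1 to 3) joins at step 9.

**Steps most likely to fail**

Step 7 (key step). Alkylation at the less hindered C3, a second Michael addition or acrylate oligomerisation may outrun C5 alkylation, and the ring closure may stall at the open-chain stage. The fallback sets out from 10 and comes back at 12. Ketone 10 would be silylated under equilibrating conditions (Me3SiCl, Et3N, DMF, 130 °C) to the more substituted trimethylsilyl enol ether F1. A fluoride-promoted Michael addition (benzyltrimethylammonium fluoride, cat., THF) to tert-butyl acrylate would then give 11, now isolated, and a separate Dieckmann condensation (KOt-Bu, THF, then AcOH) would close ring B to 12.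

Step 9. The second deprotonation at the hindered C9 methine may be incomplete, so that the mono-anion is alkylated at C7 or on oxygen, or the amide base may attack the enol triflate. The fallback sets out from 13 and comes back at 16. Acidolysis and decarboxylation of 13 (CF3CO2H, then toluene, 80 °C) would give the keto triflate F2. Its kinetic C7 enolate (LiN(i-Pr)2, −78 °C) would be dehydrogenated with N-tert-butylbenzenesulfinimidoyl chloride to the cross-conjugated enone F3. Enone F3 has C9 as its only enolisable position, so LiN(SiMe3)2 followed by 4 would give the benzylated enone F4 with the same facial preference. Hydrogenation of the enone C=C (H2, RhCl(PPh3)3) would return 16.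

Step 15. Homocoupling of acetone may dominate, cross-coupling at the hindered ketone may be sluggish, and Lewis-acid-promoted enolisation may epimerise C4. The fallback sets out from 21 and comes back at 22. Addition of dilithiated isobutyric acid (isobutyric acid, 2 LiN(i-Pr)2, THF, −78 °C) to the ketone would give the β-hydroxy acid F5. Benzenesulfonyl chloride in pyridine would close it to the spiro β-lactone F6, and thermolysis (collidine, 160 °C) would expel CO2 to give 22.

**Further compounds**

F1 | step 7 | methyl 2-[(1R)-2-methyl-3-(trimethylsilyloxy)cyclohex-2-en-1-yl]propanoate | COC(=O)C(C)[C@H]1CCCC(O[Si](C)(C)C)=C1C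
F2 | step 9 | 5α,9-dimethyl-8-oxo-trans-decal-3-en-4-yl trifluoromethanesulfonate | CC1[C@H]2CCC=C(OS(=O)(=O)C(F)(F)F)[C@]2(C)CCC1=O
F3 | step 9 | 5α,9-dimethyl-8-oxo-trans-decala-3,6-dien-4-yl trifluoromethanesulfonate | CC1[C@H]2CCC=C(OS(=O)(=O)C(F)(F)F)[C@]2(C)C=CC1=O
F4 | step 9 | 9β-(ArCH2)-5α,9α-dimethyl-8-oxo-trans-decala-3,6-dien-4-yl trifluoromethanesulfonate | COc1cc(C)c(OCc2ccccc2)c(C[C@]3(C)[C@H]4CCC=C(OS(=O)(=O)C(F)(F)F)[C@]4(C)C=CC3=O)c1
F5 | step 15 | 2-{4α-[3-(benzyloxy)-3-oxopropyl]-9β-(ArCH2)-3-hydroxy-5α,8α,9α-trimethyl-trans-decalin-3-yl}-2-methylpropanoic acid | COc1cc(C)c(OCc2ccccc2)c(C[C@]3(C)[C@H]4CCC(O)(C(C)(C)C(=O)O)[C@@H](CCC(=O)OCc5ccccc5)[C@]4(C)CC[C@H]3C)c1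
F6 | step 15 | spiro β-lactone of F5 (3,3-dimethyloxetan-2-one spiro-fused at C3 of the decalin) | COc1cc(C)c(OCc2ccccc2)c(C[C@]3(C)[C@H]4CCC5(OC(=O)C5(C)C)[C@@H](CCC(=O)OCc6ccccc6)[C@]4(C)CC[C@H]3C)c1
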